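**Retrosynthetic overview**
1. Last step: Pd(0) removal of an O-allyl group from the (Z)-5-ylidene-3-methyltetronate. The ylidene C=C comes from a vinylogous aldol and dehydration between 4-allyloxy-3-methylfuran-2(5H)-one and an α-methyl aldehyde.
2. The only stereocentre, the α-methyl carbon, is set by organocatalytic Hantzsch-ester transfer hydrogenation of the 2-methyl-2-enal. That enal comes from a Wittig reaction of a 4-methylalk-4-enal.
3. The (E)-trisubstituted alkene comes from Zr-catalysed methylalumination of pent-4-yn-1-ol, giving an (E)-vinyl iodide. This is coupled to an alkyl-9-BBN made from the 4-vinyl bisfuran (B-alkyl Suzuki).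
4. Ring order: both furans are pre-formed (3-bromofuran and 4-bromofurfural, joined as a bisfuran). The tetronate lactone is formed separately by Dieckmann cyclisation and joined last.

Assumptions: 3-methyltetronic acid is prepared (Steps 9–10) rather than bought. The TRIP enantiomer is assumed to be the one that gives the (R)-aldehyde. The exocyclic alkene is Z, as drawn in the target.

**Step 1**
Reactants: 1 (3-bromofuran); 2 (4-bromofuran-2-carbaldehyde)
Product: 3, (4-bromofuran-2-yl)(furan-3-yl)methanol
Conditions: n-BuLi, Et2O, –78 °C (3-lithiofuran); add 2 in Et2O, –78 °C, 30 min; NH4Cl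
Reagents that add atoms: none
Why: 3-Lithiofuran is stable at –78 °C and adds rapidly to the aldehyde (organolithium 1,2-addition), and the C–Br bond on the other furan survives at this temperature.

**Step 2**
Reactants: 3
Product: 4, 4-bromo-2-(furan-3-ylmethyl)furan
Conditions: Et3SiH (3 equiv), TFA (3 equiv), CH2Cl2, –20 °C, 10 min; NaHCO3 quench
Reagents that add atoms: none
Why: Ionic deoxygenation: the difurylmethyl cation is strongly stabilised and is trapped at once by silane hydride, so polymerisation is outcompeted at low temperature.

**Step 3**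
Reactants: 4; 5 (potassium vinyltrifluoroborate)
Product: 6, 2-(furan-3-ylmethyl)-4-vinylfuran
Conditions: PdCl2 (2 mol%), PPh3 (6 mol%), Cs2CO3, THF/H2O 9:1, 85 °C
Reagents that add atoms: none
Why: Suzuki–Miyaura vinylation of a heteroaryl bromide; both furans are inert to these basic conditions.

**Step 4**
Reactants: 7 (pent-4-yn-1-ol)
Product: 8, (E)-5-iodo-4-methylpent-4-en-1-ol
Conditions: Me3Al (3 equiv), cat. Cp2ZrCl2, CH2Cl2, 0 °C → rt, 6 h; then I2, THF, –30 °C
Reagents that add atoms: trimethylaluminium, C[Al](C)C (adds CH3); iodine, II (adds I)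
Why: Negishi syn-methylalumination puts Me and Al cis, so after iodinolysis the alkyl chain and I are trans, giving the E-trisubstituted vinyl iodide; the free OH is tolerated with excess AlMe3.

**Step 5**
Reactants: 6; 8
Product: 9, (E)-7-[5-(furan-3-ylmethyl)furan-3-yl]-4-methylhept-4-en-1-ol
Conditions: (i) 9-BBN (1.1 equiv rel. to 6), THF, rt, 3 h; (ii) add 8, Pd(dppf)Cl2 (5 mol%), aq. K3PO4, THF, 60 °C
Reagents that add atoms: none
Why: Anti-Markovnikov hydroboration of the vinylfuran gives the primary alkyl-9-BBN, which undergoes B-alkyl Suzuki–Miyaura coupling with the vinyl iodide with retention of alkene geometry (E).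

**Step 6**
Reactants: 9
Product: 10, (E)-7-[5-(furan-3-ylmethyl)furan-3-yl]-4-methylhept-4-enal
Conditions: Dess–Martin periodinane (1.3 equiv), NaHCO3, CH2Cl2, rt, 1 h
Reagents that add atoms: none
Why: Mild buffered oxidation of the primary alcohol; the furans and the alkene survive, and the γ,δ-unsaturated aldehyde cannot epimerise or conjugate.

**Step 7**
Reactants: 10; 11 (2-(triphenylphosphoranylidene)propanal)
Product: 12, (2E,6E)-2,6-dimethyl-9-[5-(furan-3-ylmethyl)furan-3-yl]nona-2,6-dienal
Conditions: toluene, 80 °C, 12 h
Reagents that add atoms: none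
Why: Wittig olefination with a stabilised ylide gives the E-α-methyl enal selectively.

**Step 8**
Reactants: 12
Product: 13, (R,E)-2,6-dimethyl-9-[5-(furan-3-ylmethyl)furan-3-yl]non-6-enal
Conditions: di-tert-butyl Hantzsch ester (1.2 equiv), TRIP (5 mol%, enantiomer as required for (R)-13), dibenzylamine (5 mol%), cyclohexane, 40 °C, 48 h; short silica plug and use at once
Reagents that add atoms: none
Why: Proposed new method: dibenzylammonium/chiral-phosphate (ACDC) iminium formation activates the enal, Hantzsch ester delivers hydride to the β-carbon, and the resulting enamine is protonated on its α-carbon within the chiral phosphate ion pair, setting the α-methyl stereocentre (R). Hydrolysis then releases the aldehyde; the remote trisubstituted alkene and both furans are untouched. The closest known reaction is the List/MacMillan Hantzsch-ester transfer hydrogenation of β,β-disubstituted enals and α-methylcinnamaldehydes. The new element is purely aliphatic α-methyl-β-alkyl enals, where the centre is set by enamine protonation.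

**Step 9**
Reactants: 14 (ethyl glycolate); 15 (propionyl chloride)
Product: 16, ethyl 2-(propionyloxy)acetate
Conditions: Et3N (1.2 equiv), CH2Cl2, 0 °C → rt, 2 h
Reagents that add atoms: none
Why: Simple O-acylation of the alcohol by the acid chloride.

**Step 10**
Reactants: 16
Product: 17, 3-methyltetronic acid (4-hydroxy-3-methylfuran-2(5H)-one)
Conditions: t-BuOK (2.2 equiv), THF, 0 °C → rt, 3 h; 1 M HCl
Reagents that add atoms: none
Why: Dieckmann (Lacey–Dieckmann) condensation: the propionate enolate attacks the ethyl ester in a 5-exo closure, and the product is trapped as its enolate.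

**Step 11**
Reactants: 17; 18 (allyl alcohol)
Product: 19, 4-allyloxy-3-methylfuran-2(5H)-one
Conditions: PPh3, DIAD, THF, 0 °C → rt
Reagents that add atoms: none
Why: Mitsunobu O-alkylation of the acidic vinylogous acid gives the allyl vinylogous ester.

**Step 12**
Reactants: 13; 19
Product: 20, aldol adduct 5-[1-hydroxy-(2R)-2,6-dimethyl-9-Ar-non-6-enyl]-4-allyloxy-3-methylfuran-2(5H)-one (Ar = 5-(furan-3-ylmethyl)furan-3-yl; new carbinol and C5 centres as a diastereomer mixture)
Conditions: LDA (1.05 equiv), THF, –78 °C, 30 min; add 13, –78 °C, 1 h; NH4Cl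
Reagents that add atoms: none
Why: Deprotonation of 19 at C5 gives the γ-dienolate, which adds to the aldehyde in a vinylogous aldol; the stoichiometric, cold, short exposure preserves the α-methyl centre, and the two new centres are destroyed in the next step.

**Step 13**
Reactants: 20
Product: 21, (Z)-4-allyloxy-3-methyl-5-ylidene-furan-2(5H)-one with the (R)-CH(CH3) centre
Conditions: MsCl (1.5 equiv), Et3N (3 equiv), CH2Cl2, 0 °C, 1 h; then DBU (2 equiv), 0 °C → rt, 2 h
Reagents that add atoms: none
Why: Mesylation followed by E1cB elimination through the acidic C5–H (γ to the lactone carbonyl) gives the thermodynamically preferred Z-ylidene, with the alkyl group cis to ring O1 and away from the OAllyl group. The stereocentre is not involved in the elimination.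

**Step 14**
Reactants: 21
Product: 22, target (R,Z,E)-4-hydroxy-3-methyl-5-ylidene tetronic acid
Conditions: Pd(PPh3)4 (5 mol%), morpholine (5 equiv), THF, rt, 1 h; pH 3 workup (0.5 M KHSO4), rapid extraction
Reagents that add atoms: none
Why: Tsuji–Trost-type Pd(0) deallylation, with morpholine as the allyl acceptor, releases the tetronic acid under neutral conditions that spare the furans, both alkenes and the stereocentre.

**Compound list**
1 | 3-bromofuran | Brc1ccoc1 | starting material
2 | 4-bromofuran-2-carbaldehyde | O=Cc1cc(Br)co1 | starting material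
3 | (4-bromofuran-2-yl)(furan-3-yl)methanol | OC(c1cc(Br)co1)c1ccoc1 | intermediate
4 | 4-bromo-2-(furan-3-ylmethyl)furan | Brc1coc(Cc2ccoc2)c1 | intermediate
5 | potassium vinyltrifluoroborate | [K+].C=C[B-](F)(F)F | starting material
6 | 2-(furan-3-ylmethyl)-4-vinylfuran | C=Cc1coc(Cc2ccoc2)c1 | intermediate
7 | pent-4-yn-1-ol | C#CCCCO | starting material
8 | (E)-5-iodo-4-methylpent-4-en-1-ol | OCCC/C(C)=C/I | intermediate
9 | (E)-7-[5-(furan-3-ylmethyl)furan-3-yl]-4-methylhept-4-en-1-ol | OCCC/C(C)=C/CCc1coc(Cc2ccoc2)c1 | intermediate
10 | (E)-7-[5-(furan-3-ylmethyl)furan-3-yl]-4-methylhept-4-enal | O=CCC/C(C)=C/CCc1coc(Cc2ccoc2)c1 | intermediate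
11 | 2-(triphenylphosphoranylidene)propanal | CC(=[P](c1ccccc1)(c1ccccc1)c1ccccc1)C=O | starting material
12 | (2E,6E)-2,6-dimethyl-9-Ar-nona-2,6-dienal | O=C/C(C)=C/CC/C(C)=C/CCc1coc(Cc2ccoc2)c1 | intermediate
13 | (R,E)-2,6-dimethyl-9-Ar-non-6-enal | O=C[C@H](C)CCC/C(C)=C/CCc1coc(Cc2ccoc2)c1 | intermediate
14 | ethyl glycolate | OCC(=O)OCC | starting material
15 | propionyl chloride | CCC(Cl)=O | starting material
16 | ethyl 2-(propionyloxy)acetate | CCC(=O)OCC(=O)OCC | intermediate
17 | 3-methyltetronic acid | CC1=C(O)COC1=O | intermediate
18 | allyl alcohol | C=CCO | starting material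
19 | 4-allyloxy-3-methylfuran-2(5H)-one | C=CCOC1=C(C)C(=O)OC1 | intermediate
20 | aldol adduct (diastereomer mixture at the new centres) | C=CCOC1=C(C)C(=O)OC1C(O)[C@H](C)CCC/C(C)=C/CCc1coc(Cc2ccoc2)c1 | intermediate
21 | (Z)-4-allyloxy-5-ylidene tetronate | CC1=C(OCC=C)/C(=C/[C@H](C)CCC/C(C)=C/CCc2coc(Cc3ccoc3)c2)OC1=O | intermediate
22 | target | CC1=C(O)/C(=C/[C@H](C)CCC/C(C)=C/CCc2coc(Cc3ccoc3)c2)OC1=O | target

**Totals**
- Total steps: 14.
- Longest linear sequence: 10 (Steps 1, 2, 3, 5, 6, 7, 8, 12, 13, 14).

**Three steps most likely to fail**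
1. **Step 8 (new enamine-protonation transfer hydrogenation):** ee may be modest for an aliphatic α-methyl enal, and the product aldehyde can racemise. Fallback: an Evans route using known chemistry. Convert alcohol 9 to its primary iodide (I2, PPh3, imidazole) and alkylate the (S)-4-benzyl-3-propionyloxazolidinone sodium enolate. Remove the auxiliary with LiBH4, then oxidise with DMP to give aldehyde 13 (R).
2. **Step 2 (ionic deoxygenation of the difurylmethanol):** the difurylmethyl cation or product may polymerise under TFA. Fallback: a radical route. Convert 3 to its O-phenyl thiocarbonate (PhOC(S)Cl, pyridine) and reduce with Bu3SnH/AIBN at 80 °C.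
3. **Step 13 (E1cB dehydration):** DBU may cause partial epimerisation of the allylic stereocentre or erode Z-selectivity. Fallback: a Wittig route. Brominate 19 at C5 (NBS), make the phosphonium salt (PPh3), and react with aldehyde 13 under mild base (DBU, CH2Cl2, 0 °C) to form the Z-ylidene directly, avoiding the strongly basic aldol and elimination sequence.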